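**Remark on the chemistry (assumptions):** 1, 2, 7 and 10 are taken as purchasable. 8, 11 and 12 are written without double-bond geometry because isomer mixtures are expected and the geometry is lost in the next step. 13 is racemic and transient.

## Structural features

The target 17 is a linear triaryl bis-ether of the phlorotannin type: three benzene rings (A, B, C) joined by two diaryl ether oxygens, with no chain and no stereocentre, so no question of neighbouring stereocentres arises. Ring A is a 3,5-dihydroxyphenyl group bound through oxygen to C1 of ring B. Ring B carries hydroxyls at C2 and C6 on either side of that oxygen and the second ether oxygen at C4. Ring C is a phloroglucinol ring bound through its C1 oxygen, with hydroxyls at C2, C4 and C6 and bromine at C3. Each ether oxygen therefore sits on a carbon flanked by two oxygenated carbons (C1 of ring B, C1 of ring C), which makes these aryl–oxygen bonds hindered. The free hexaphenol is sensitive to air and base, and the C–Br bond on the most electron-rich ring is exposed to hydrogenolysis, halogen–metal exchange and acid-induced loss; the phenols are therefore carried as methyl ethers, and alkyllithiums and hydrogenation are avoided once bromine is in place. The real difficulty is twofold: placing a single bromine on one of three electron-rich rings (helped by the equivalence of C3 and C5 of ring C), and building the meta oxygenation of ring A, which electrophilic substitution cannot deliver. The key step exploits ring A as a phloroglucinol mono-ether: the oxygens at C3 and C5 map onto the two carbonyl oxygens of an acetoacetate, the oxygen-bearing C1 onto the oxygen-bearing carbon of an aryl alkynyl ether, and C2 can carry an ester that is later lost as CO2.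

## Logic of the disconnections

**17 ⇒ 16.** The five O–CH3 bonds on rings B and C are cut. The hexaphenol is too oxidisable to carry through C–O couplings, bromination and base, so it is unmasked last. The gain is that every earlier intermediate is a robust, chromatographable methyl ether. The forward step needs a Lewis-acid dealkylation that leaves the C–Br bond and both diaryl ethers intact.

**16 ⇒ 14 (through 15).** The C2–H bond of ring A is traced back to a C2–CO2CH3 bond. The ester is what polarises the two-carbon partner in the ring synthesis, and a carboxyl between two ring oxygens leaves easily. The gain is that 16 becomes the product of a ring-forming reaction. The forward step must hydrolyse a doubly ortho-substituted ester and decarboxylate; it is placed before the demethylation so that only a resorcinol, not the hexaphenol, meets hot base.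

**14 ⇒ 9 + 12.** Ring A bonds C1–C6 and C2–C3 are cut. This places the ether oxygen on a carbon that never has to be functionalised on an arene and fixes the 1,3,5-oxygen pattern by connectivity. The gain is the largest of the route: ring A is reduced to a four-carbon diene and a two-carbon alkynyl ether on the ring B oxygen. The forward step needs the CH2 terminus of 12 to bond to the oxygen-bearing alkyne carbon of 9, and the adduct to aromatise by loss of methanol.

**12 ⇒ 11 ⇒ 10.** The two O–Si bonds are cut in turn. 12 is moisture-sensitive and is best made fresh; each silylation is a standard enolisation. The demand is γ-deprotonation of 11 without C-silylation.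

**9 ⇒ 8 ⇒ 6 + 7.** One π bond of the alkyne is traced back to H and Cl on adjacent carbons, then the O–C(sp2) bond is cut. The alkynyl ether cannot be made with alkyllithium reagents once the aryl bromide is present, so it is built by vinylic substitution and elimination. The gain is that the whole A-ring precursor hangs on a phenol. The forward steps need monosubstitution of 7 and loss of chloride, not aryloxide, from 8.

**6 ⇒ 4 (through 5).** The C1–O bond of ring B is traced back to a C1–CHO bond. The formyl group activates the bromide of 2 for C–O coupling, deactivates ring B during bromination, and becomes the phenol without any protecting group. The demand is aryl migration in the peracid oxidation.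

**4 ⇒ 3.** The C3–Br bond of ring C is cut. Bromine is introduced when ring C is the only strongly activated ring present and ring A does not yet exist. The demand is monobromination on ring C only.

**3 ⇒ 1 + 2.** The C4–O bond of ring B is cut. This pairs an electron-rich phenol with an unhindered, formyl-activated aryl bromide, the favourable polarity for copper-catalysed etherification. The gain is two simple purchasable arenes. The demand is coupling of a phenol with two ortho substituents.

## Other disconnections considered

**Alternative 1:** The cut removes three bonds of ring C. The ring is assembled from the four-carbon unit of a ring A–B cyclobutenone, 4-[4-(3,5-dimethoxyphenoxy)-3,5-dimethoxyphenoxy]-3-ethoxycyclobut-2-en-1-one A1, and the two carbons of (ethoxyethynyl)trimethylsilane A2. On heating, A1 would open to a vinylketene that adds A2 in a [2+2] sense. 4π opening and 6π closure would then give 6-[4-(3,5-dimethoxyphenoxy)-3,5-dimethoxyphenoxy]-3,5-diethoxy-2-(trimethylsilyl)phenol A3, with silicon on the carbon meant for bromine. Ipso-bromodesilylation and cleavage of seven alkyl ethers would follow.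

- In its favour: the pericyclic cascade has a strict, well-understood regiochemistry, needs no metal or base, and the silyl group can steer the electrophile to ring C by ipso substitution.
- Against it here: A1 must itself be built (for instance from an aryloxyketene and an alkoxyacetylene), which adds steps and a thermally and hydrolytically delicate intermediate. In A3 the ring C carbon between the two ethoxy groups is still C–H and para to the free hydroxyl, and ring A offers three strongly activated C–H positions, so the electrophile has choices besides the C–Si bond. Because C3 and C5 of ring C are equivalent in the target, the marker decides only which ring is brominated, not which position.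
- Comparison, structure: the chosen plan brominates while ring B is formyl-deactivated and ring A is absent, so the competition A3 must win does not arise.
- Comparison, mechanism: the benzannulation is the better-precedented ring synthesis, and on this point the alternative is the better plan, since the chosen cycloaddition uses an untried class of dienophile.
- Comparison, step economy: the alternative is expected to be longer (cyclobutenone synthesis, two more ether cleavages). The final dealkylation is equal in both.

**Alternative 2:** The cut removes the two C–O bonds at C3 and C5 of ring A, which stays a plain phenyl group until late. O-Phenylation of 6 would give 2-bromo-4-(3,5-dimethoxy-4-phenoxyphenoxy)-1,3,5-trimethoxybenzene A4. [Ir(OMe)(cod)]2 with 4,4'-di-tert-butyl-2,2'-bipyridine and B2pin2 would borylate both meta positions of the phenyl ring, and Oxone would oxidise the boronates to 5-[4-(3-bromo-2,4,6-trimethoxyphenoxy)-2,6-dimethoxyphenoxy]benzene-1,3-diol A5, which is the same substance as 16.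

- In its favour: two steps from 6 to 16 in place of four, no diene synthesis and no moisture-sensitive alkynyl ether. The remaining C–H bonds of rings B and C each lie between two substituents and should be left alone by a sterically governed catalyst, and the C–Br bond is tolerated.
- Against it here: on a monosubstituted ring the para position is as accessible as the meta positions. A first borylation there cannot lead to the 3,5-pattern, so a substantial part of the material is expected to be diverted, and the diboronate must be separated from mono-borylated products. Peroxymonosulfate may also over-oxidise so electron-rich a triaryl ether.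
- Comparison, structure: equal, since both plans share steps 1–3 and the same penultimate compound and final step.
- Comparison, mechanism: the chosen plan fixes the 1,3,5-pattern by the connectivity of 9 and 12, whereas the alternative relies on kinetic site selectivity with no directing element.
- Comparison, step economy: the alternative is the better plan.

**Alternative 3:** The cut removes ring C bonds C2–C3 and C5–C6. Ring C comes from the central carbon and both ester carbons of dimethyl 2-[4-(3,5-dimethoxyphenoxy)-3,5-dimethoxyphenoxy]propanedioate A6 and the C–CO–C unit of dimethyl 3-oxopentanedioate A7. NaOMe would bring about two Claisen condensations to give dimethyl 5-[4-(3,5-dimethoxyphenoxy)-3,5-dimethoxyphenoxy]-2,4,6-trihydroxyisophthalate A8. Hydrolysis, double decarboxylation, monobromination and demethylation would follow.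

- In its favour: cheap reagents, a phloroglucinol pattern fixed by construction, and traceless carboxyl groups. This last idea is the same as in the chosen plan, and on it the two are equal.
- Against it here: the base deprotonates the acidic C–H of A6, which shuts down its esters as acyl donors, and A7 self-condenses under the same conditions, so the double condensation has to outrun both. Bromine must then be placed on ring C in the presence of a 3,5-dimethoxyphenyl ring A that is itself strongly activated, and the two equivalent open positions of ring C invite dibromination.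
- Comparison, structure: both plans grow an oxygenated ring from acyclic carbonyl compounds onto a pre-formed aryl ether oxygen, but the chosen plan settles the bromine early under formyl control.
- Comparison, mechanism: one C–C bond-forming event with a strongly nucleophilic diene stands against two condensations that fight an unfavourable acidity.
- Comparison, step economy: about equal in length; in reagent cost the alternative is the better plan.

Key step: step 8

## Route

**Step 1**
Reactants: 1 2,4,6-trimethoxyphenol; 2 4-bromo-2,6-dimethoxybenzaldehyde
Product: 3 2,6-dimethoxy-4-(2,4,6-trimethoxyphenoxy)benzaldehyde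
Conditions: CuI (10 mol %), picolinic acid (20 mol %), K3PO4, DMSO, 90 °C, Ar
Reagents that add atoms: none
Why: Ullmann-type O-arylation catalysed by monovalent copper; the bromide is unhindered and activated by the para formyl group, the phenol is electron-rich, and the picolinate ligand suits phenols with two ortho substituents; argon keeps the phenoxide from oxidation.

**Step 2**
Reactants: 3 2,6-dimethoxy-4-(2,4,6-trimethoxyphenoxy)benzaldehyde
Product: 4 4-(3-bromo-2,4,6-trimethoxyphenoxy)-2,6-dimethoxybenzaldehyde
Conditions: NBS (1.0 equiv), MeCN, −20 °C → 0 °C
Reagents that add atoms: N-bromosuccinimide, O=C1CCC(=O)N1Br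
Why: Electrophilic aromatic bromination; ring C is a 1,3,5-trimethoxybenzene-type ring whereas all three oxygens of ring B are conjugated to the formyl group, so ring C should react first; its two open positions are equivalent and the first bromine deactivates the ring, so one equivalent should stop at the monobromide.

**Step 3**
Reactants: 4 4-(3-bromo-2,4,6-trimethoxyphenoxy)-2,6-dimethoxybenzaldehyde
Product: 6 4-(3-bromo-2,4,6-trimethoxyphenoxy)-2,6-dimethoxyphenol, via aryl formate 5 (not isolated)
Conditions: mCPBA, CH2Cl2, 0 °C → rt; then K2CO3 (cat.), MeOH, rt
Reagents that add atoms: 3-chloroperoxybenzoic acid, OOC(=O)c1cccc(Cl)c1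
Why: Baeyer–Villiger (Dakin-type) oxidation of a benzaldehyde with ortho and para oxygen donors, in which the aryl group migrates to give formate 5; mild methanolysis frees the phenol, and the ethers and C–Br bond are untouched.

**Step 4**
Reactants: 6 4-(3-bromo-2,4,6-trimethoxyphenoxy)-2,6-dimethoxyphenol; 7 methyl 3,3-dichloroprop-2-enoate
Product: 8 methyl 3-[4-(3-bromo-2,4,6-trimethoxyphenoxy)-2,6-dimethoxyphenoxy]-3-chloroprop-2-enoate
Conditions: 7 (1.5 equiv), K2CO3, DMF, 0 °C → rt
Reagents that add atoms: none
Why: Addition–elimination (nucleophilic vinylic substitution) of the phenoxide at the β-carbon of the dichloroacrylate; excess 7, the lower electrophilicity of the β-aryloxy product and the two ortho methoxy groups should hold the reaction at monosubstitution.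

**Step 5**
Reactants: 8 methyl 3-[4-(3-bromo-2,4,6-trimethoxyphenoxy)-2,6-dimethoxyphenoxy]-3-chloroprop-2-enoate
Product: 9 methyl 3-[4-(3-bromo-2,4,6-trimethoxyphenoxy)-2,6-dimethoxyphenoxy]prop-2-ynoate
Conditions: LiN(SiMe3)2 (1.2 equiv), THF, −78 °C → 0 °C
Reagents that add atoms: none
Why: Base-induced dehydrochlorination of a 1-chloro-1-aryloxyalkene to an aryl alkynyl ether, the same reaction type as the formation of ynol ethers from halo-enol ethers; the ester acidifies the vinylic hydrogen, the labile α-carbanion lets both double-bond isomers expel chloride, and the hindered silylamide should not add to the ynoate, which is kept dry and used at once.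

**Step 6**
Reactants: 10 methyl 3-oxobutanoate (methyl acetoacetate)
Product: 11 methyl 3-(trimethylsilyloxy)but-2-enoate
Conditions: TMSCl, Et3N, hexane, rt
Reagents that add atoms: chlorotrimethylsilane, C[Si](C)(C)Cl
Why: O-silylation of the enol of a β-keto ester (silyl enol ether formation) under soft enolisation.

**Step 7**
Reactants: 11 methyl 3-(trimethylsilyloxy)but-2-enoate
Product: 12 1-methoxy-1,3-bis(trimethylsilyloxy)buta-1,3-diene
Conditions: LiN(i-Pr)2, TMSCl, THF, −78 °C → rt
Reagents that add atoms: chlorotrimethylsilane, C[Si](C)(C)Cl
Why: γ-Deprotonation of the silyl enol ether and O-silylation of the dienolate to the silyl ketene acetal, the standard preparation of 1-alkoxy-1,3-bis(silyloxy)dienes; the diene is distilled and used fresh.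

**Step 8**
Reactants: 9 methyl 3-[4-(3-bromo-2,4,6-trimethoxyphenoxy)-2,6-dimethoxyphenoxy]prop-2-ynoate; 12 1-methoxy-1,3-bis(trimethylsilyloxy)buta-1,3-diene
Product: 14 methyl 2-[4-(3-bromo-2,4,6-trimethoxyphenoxy)-2,6-dimethoxyphenoxy]-4,6-dihydroxybenzoate, via cyclohexadiene cycloadduct 13 (not isolated)
Conditions: 12 (3 equiv), PhMe, 100 °C (sealed tube); then 1 M HCl, THF, rt
Reagents that add atoms: none
Why: Proposed new method: the CH2 terminus of 12 (ring A C6, the most nucleophilic diene carbon) should bond to the aryloxy-bearing alkyne carbon of 9 (C1), which the conjugated ester makes the electrophilic β-position, while the ketene acetal carbon (C3) bonds to the ester-bearing α-carbon (C2), in an asynchronous [4+2] cycloaddition or its stepwise Mukaiyama–Michael/ring-closure equivalent; the closest known reaction type is the Diels–Alder/aromatisation of 1-alkoxy-1,3-bis(silyloxy)dienes with propiolates, alkynones and acetylenedicarboxylates to resorcinol esters, not yet extended to 3-aryloxypropiolates. The aryloxy group is a weak donor because its two ortho methoxy groups twist it out of conjugation, so the alkyne should keep enough dienophile character. Ring A is closed by intermolecular [4+2] cycloaddition, bonds C1–C6 and C2–C3 forming in one operation (6-exo-trig acylation after Michael addition if stepwise). Cycloadduct 13 aromatises on acid work-up by loss of methanol from its ketal carbon and hydrolysis of both silyl ethers. No stereocentre is created that survives, since the ketal carbon of 13 is racemic and becomes sp2. The selectivity needed is regiochemical, ether oxygen meta to both hydroxyls, and it is secured by the ester polarisation of the alkyne. A stepwise closure onto the propiolate ester instead would give the 4-aryloxy-2,6-dihydroxybenzoate isomer, which converges on 16 in step 9. The aryl bromide, methyl ethers and diaryl ether are inert to neutral heating and brief dilute acid.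

**Step 9**
Reactants: 14 methyl 2-[4-(3-bromo-2,4,6-trimethoxyphenoxy)-2,6-dimethoxyphenoxy]-4,6-dihydroxybenzoate
Product: 16 5-[4-(3-bromo-2,4,6-trimethoxyphenoxy)-2,6-dimethoxyphenoxy]benzene-1,3-diol, via benzoic acid 15 (not isolated)
Conditions: 4 M NaOH, MeOH–H2O, 90 °C, Ar; then HCl to pH 2, 70 °C
Reagents that add atoms: none
Why: Saponification of the resorcylate ester, then decarboxylation of the 2,4,6-trioxygenated benzoic acid 15 by ipso-protonation on warming in acid; methyl ethers, diaryl ethers and C–Br are stable to aqueous base, and running this before demethylation keeps the hexaphenol away from base.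

**Step 10**
Reactants: 16 5-[4-(3-bromo-2,4,6-trimethoxyphenoxy)-2,6-dimethoxyphenoxy]benzene-1,3-diol
Product: 17 5-[4-(3-bromo-2,4,6-trihydroxyphenoxy)-2,6-dihydroxyphenoxy]benzene-1,3-diol
Conditions: BBr3 (12 equiv), CH2Cl2, −78 °C → rt; then H2O, 0 °C
Reagents that add atoms: none
Why: Lewis-acid cleavage of aryl methyl ethers by BBr3 (boron complexation, then SN2 attack of bromide on methyl); diaryl ethers offer no SN2 site and the C–Br bond is inert, and a cold quench with prompt extraction limits contact of the bromophloroglucinol ring with aqueous HBr.

## Compound list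

1 | 2,4,6-trimethoxyphenol | COc1cc(OC)c(O)c(OC)c1 | starting material
2 | 4-bromo-2,6-dimethoxybenzaldehyde | COc1cc(Br)cc(OC)c1C=O | starting material
3 | 2,6-dimethoxy-4-(2,4,6-trimethoxyphenoxy)benzaldehyde | COc1cc(OC)c(Oc2cc(OC)c(C=O)c(OC)c2)c(OC)c1 | intermediate
4 | 4-(3-bromo-2,4,6-trimethoxyphenoxy)-2,6-dimethoxybenzaldehyde | COc1cc(OC)c(Oc2cc(OC)c(C=O)c(OC)c2)c(OC)c1Br | intermediate
5 | 4-(3-bromo-2,4,6-trimethoxyphenoxy)-2,6-dimethoxyphenyl formate | COc1cc(OC)c(Oc2cc(OC)c(OC=O)c(OC)c2)c(OC)c1Br | intermediate
6 | 4-(3-bromo-2,4,6-trimethoxyphenoxy)-2,6-dimethoxyphenol | COc1cc(OC)c(Oc2cc(OC)c(O)c(OC)c2)c(OC)c1Br | intermediate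
7 | methyl 3,3-dichloroprop-2-enoate | COC(=O)C=C(Cl)Cl | starting material
8 | methyl 3-[4-(3-bromo-2,4,6-trimethoxyphenoxy)-2,6-dimethoxyphenoxy]-3-chloroprop-2-enoate (mixture of double-bond isomers) | COC(=O)C=C(Cl)Oc1c(OC)cc(Oc2c(OC)cc(OC)c(Br)c2OC)cc1OC | intermediate
9 | methyl 3-[4-(3-bromo-2,4,6-trimethoxyphenoxy)-2,6-dimethoxyphenoxy]prop-2-ynoate | COC(=O)C#COc1c(OC)cc(Oc2c(OC)cc(OC)c(Br)c2OC)cc1OC | intermediate
10 | methyl 3-oxobutanoate | CC(=O)CC(=O)OC | starting material
11 | methyl 3-(trimethylsilyloxy)but-2-enoate (geometry not defined) | COC(=O)C=C(C)O[Si](C)(C)C | intermediate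
12 | 1-methoxy-1,3-bis(trimethylsilyloxy)buta-1,3-diene (geometry not defined) | COC(O[Si](C)(C)C)=CC(=C)O[Si](C)(C)C | intermediate
13 | methyl 2-[4-(3-bromo-2,4,6-trimethoxyphenoxy)-2,6-dimethoxyphenoxy]-6-methoxy-4,6-bis(trimethylsilyloxy)cyclohexa-1,4-diene-1-carboxylate (racemic) | COC(=O)C1=C(Oc2c(OC)cc(Oc3c(OC)cc(OC)c(Br)c3OC)cc2OC)CC(O[Si](C)(C)C)=CC1(OC)O[Si](C)(C)C | intermediate
14 | methyl 2-[4-(3-bromo-2,4,6-trimethoxyphenoxy)-2,6-dimethoxyphenoxy]-4,6-dihydroxybenzoate | COC(=O)c1c(O)cc(O)cc1Oc1c(OC)cc(Oc2c(OC)cc(OC)c(Br)c2OC)cc1OC | intermediate
15 | 2-[4-(3-bromo-2,4,6-trimethoxyphenoxy)-2,6-dimethoxyphenoxy]-4,6-dihydroxybenzoic acid | OC(=O)c1c(O)cc(O)cc1Oc1c(OC)cc(Oc2c(OC)cc(OC)c(Br)c2OC)cc1OC | intermediate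
16 | 5-[4-(3-bromo-2,4,6-trimethoxyphenoxy)-2,6-dimethoxyphenoxy]benzene-1,3-diol | Oc1cc(O)cc(Oc2c(OC)cc(Oc3c(OC)cc(OC)c(Br)c3OC)cc2OC)c1 | intermediate
17 | 5-[4-(3-bromo-2,4,6-trihydroxyphenoxy)-2,6-dihydroxyphenoxy]benzene-1,3-diol | Oc1cc(O)cc(Oc2c(O)cc(Oc3c(O)cc(O)c(Br)c3O)cc2O)c1 | target

## Step count and least certain steps

Total: 10 steps. Longest linear sequence: 8 steps (1, 2, 3, 4, 5, 8, 9, 10); steps 6 and 7 form the diene branch.

**Step 8 (key step; carries the label "Proposed new method:").** The donor-substituted alkyne may be too sluggish a dienophile, so the diene may be consumed by silyl migration or hydrolysis before it adds. A [2+2] addition of the silyl enol ether to the ynoate may compete, and unreacted alkynyl ether would be hydrated on work-up. The fallback uses known chemistry, sets out from 6 and returns at 17. Ullmann-type coupling of 6 with 1-iodo-3,5-dimethoxybenzene (CuI, picolinic acid, K3PO4, DMSO, 90 °C) should engage the aryl iodide in preference to the hindered, electron-rich C–Br bond of ring C. It would give 2-bromo-4-[4-(3,5-dimethoxyphenoxy)-3,5-dimethoxyphenoxy]-1,3,5-trimethoxybenzene F1. BBr3 in CH2Cl2 would then cleave all seven methyl ethers to 17. Ring A is then bought, not built.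

**Step 5.** From the isomer of 8 with hydrogen anti to the aryloxy group, aryloxide may be eliminated in place of chloride. The product may also suffer conjugate addition of the amide base or of traces of water. The fallback sets out from 8 and 10 and returns at 16. The dianion of 10 (LiN(i-Pr)2, 2 equiv, THF, −78 °C) should attack the chlorine-bearing carbon of 8 through its terminal carbon and expel chloride. This would give dimethyl 3-[4-(3-bromo-2,4,6-trimethoxyphenoxy)-2,6-dimethoxyphenoxy]-5-oxohept-2-enedioate F2. NaOMe in MeOH would close ring A by Claisen condensation to methyl 4-[4-(3-bromo-2,4,6-trimethoxyphenoxy)-2,6-dimethoxyphenoxy]-2,6-dihydroxybenzoate F3. Under the conditions of step 9 this would pass through 4-[4-(3-bromo-2,4,6-trimethoxyphenoxy)-2,6-dimethoxyphenoxy]-2,6-dihydroxybenzoic acid F4 and lose CO2 to give 16.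

**Step 1.** The very electron-rich phenoxide may be oxidised under copper catalysis, and the two ortho methoxy groups may slow C–O bond formation so that the aldehyde degrades in hot basic DMSO. The fallback is metal-free, sets out from 1 and returns at 3. The phenoxide of 1 (K2CO3, DMF, 0 °C → rt) should displace the para fluorine of 2,4,6-trifluorobenzaldehyde to give 2,6-difluoro-4-(2,4,6-trimethoxyphenoxy)benzaldehyde F5. NaOMe in MeOH at 60 °C would then replace the two fluorines ortho to the formyl group, fluoride being displaced far more readily than aryloxide, to give 3.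

**Step 2.** Site selectivity may be incomplete, with some bromination on ring B or a second bromination on ring C. The fallback sets out from 1 and returns at 4. Acetylation (Ac2O, pyridine) would give 2,4,6-trimethoxyphenyl acetate F6, and NBS in MeCN would give 3-bromo-2,4,6-trimethoxyphenyl acetate F7. Methanolysis (K2CO3 cat., MeOH) would give 3-bromo-2,4,6-trimethoxyphenol F8. Coupling of F8 with 2 under the conditions of step 1 would lead to 4, since the formyl-activated, unhindered bromide of 2 should react in preference to the flanked bromide of F8.

**Step 9.** Saponification of the doubly ortho-substituted ester may be incomplete, or the resorcinol dianion may degrade oxidatively in hot base. The fallback sets out from 14 and returns at 17. BBr3 (CH2Cl2, −78 °C → rt, prolonged) should cleave the five aryl methyl ethers and, through the boron chelate of the salicylate, the ester methyl. This would give 2-[4-(3-bromo-2,4,6-trihydroxyphenoxy)-2,6-dihydroxyphenoxy]-4,6-dihydroxybenzoic acid F9, which should lose CO2 in water at 80 °C under argon to give 17.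

## Further compounds

F1 | step 8 | 2-bromo-4-[4-(3,5-dimethoxyphenoxy)-3,5-dimethoxyphenoxy]-1,3,5-trimethoxybenzene | COc1cc(OC)cc(Oc2c(OC)cc(Oc3c(OC)cc(OC)c(Br)c3OC)cc2OC)c1
F2 | step 5 | dimethyl 3-[4-(3-bromo-2,4,6-trimethoxyphenoxy)-2,6-dimethoxyphenoxy]-5-oxohept-2-enedioate | COC(=O)C=C(Oc1c(OC)cc(Oc2c(OC)cc(OC)c(Br)c2OC)cc1OC)CC(=O)CC(=O)OC
F3 | step 5 | methyl 4-[4-(3-bromo-2,4,6-trimethoxyphenoxy)-2,6-dimethoxyphenoxy]-2,6-dihydroxybenzoate | COC(=O)c1c(O)cc(Oc2c(OC)cc(Oc3c(OC)cc(OC)c(Br)c3OC)cc2OC)cc1O
F4 | step 5 | 4-[4-(3-bromo-2,4,6-trimethoxyphenoxy)-2,6-dimethoxyphenoxy]-2,6-dihydroxybenzoic acid | OC(=O)c1c(O)cc(Oc2c(OC)cc(Oc3c(OC)cc(OC)c(Br)c3OC)cc2OC)cc1O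
F5 | step 1 | 2,6-difluoro-4-(2,4,6-trimethoxyphenoxy)benzaldehyde | COc1cc(OC)c(Oc2cc(F)c(C=O)c(F)c2)c(OC)c1
F6 | step 2 | 2,4,6-trimethoxyphenyl acetate | CC(=O)Oc1c(OC)cc(OC)cc1OC
F7 | step 2 | 3-bromo-2,4,6-trimethoxyphenyl acetate | CC(=O)Oc1c(OC)cc(OC)c(Br)c1OC
F8 | step 2 | 3-bromo-2,4,6-trimethoxyphenol | Oc1c(OC)cc(OC)c(Br)c1OC
F9 | step 9 | 2-[4-(3-bromo-2,4,6-trihydroxyphenoxy)-2,6-dihydroxyphenoxy]-4,6-dihydroxybenzoic acid | OC(=O)c1c(O)cc(O)cc1Oc1c(O)cc(Oc2c(O)cc(O)c(Br)c2O)cc1O
A1 | alternative 1 | 4-[4-(3,5-dimethoxyphenoxy)-3,5-dimethoxyphenoxy]-3-ethoxycyclobut-2-en-1-one (racemic) | CCOC1=CC(=O)C1Oc1cc(OC)c(Oc2cc(OC)cc(OC)c2)c(OC)c1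
A2 | alternative 1 | (ethoxyethynyl)trimethylsilane | CCOC#C[Si](C)(C)C
A3 | alternative 1 | 6-[4-(3,5-dimethoxyphenoxy)-3,5-dimethoxyphenoxy]-3,5-diethoxy-2-(trimethylsilyl)phenol | COc1cc(OC)cc(Oc2c(OC)cc(Oc3c(OCC)cc(OCC)c([Si](C)(C)C)c3O)cc2OC)c1
A4 | alternative 2 | 2-bromo-4-(3,5-dimethoxy-4-phenoxyphenoxy)-1,3,5-trimethoxybenzene | COc1cc(OC)c(Br)c(OC)c1Oc1cc(OC)c(Oc2ccccc2)c(OC)c1
A5 | alternative 2 | 5-[4-(3-bromo-2,4,6-trimethoxyphenoxy)-2,6-dimethoxyphenoxy]benzene-1,3-diol | Oc1cc(O)cc(Oc2c(OC)cc(Oc3c(OC)cc(OC)c(Br)c3OC)cc2OC)c1
A6 | alternative 3 | dimethyl 2-[4-(3,5-dimethoxyphenoxy)-3,5-dimethoxyphenoxy]propanedioate | COC(=O)C(Oc1cc(OC)c(Oc2cc(OC)cc(OC)c2)c(OC)c1)C(=O)OC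
A7 | alternative 3 | dimethyl 3-oxopentanedioate | COC(=O)CC(=O)CC(=O)OC
A8 | alternative 3 | dimethyl 5-[4-(3,5-dimethoxyphenoxy)-3,5-dimethoxyphenoxy]-2,4,6-trihydroxyisophthalate | COC(=O)c1c(O)c(Oc2cc(OC)c(Oc3cc(OC)cc(OC)c3)c(OC)c2)c(O)c(C(=O)OC)c1O
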